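Ring A (the central benzene) carries the quinone methide carbon C-alpha on C1 and a 4-hydroxyphenyl group on C2, directly beside the arylethynyl group on C6 (C5 bears CH2OH). Both crowded bonds, C2–aryl and C1–C-alpha, are cut back to a C1–C2 aryne. In one flask an aryllithium removes C1–H of a 4-fluoro-2-(arylethynyl)benzyl silyl ether, LiF is lost, a second aryllithium adds at C2 and the C1 lithium so formed is captured by a diaryl ketone. The precursor is therefore a simple fluoroarene made by two Sonogashira couplings. All five hydroxyl groups travel as triisopropylsilyl ethers, and fluoride in an acidic buffer unveils the quinone methide.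

Key step: step 7

Remark on the chemistry: (2-bromo-4-fluorophenyl)methanol, 4-iodophenol, 4,4'-dihydroxybenzophenone and ethynyltrimethylsilane are taken as catalogue chemicals. TIPS = triisopropylsilyl. The target has no stereocentre and no configurational double bond, so no descriptor is needed.

Step 1
Reactants: 1 (2-bromo-4-fluorophenyl)methanol
Product: 2 [(2-bromo-4-fluorobenzyl)oxy]triisopropylsilane
Conditions: TIPSCl (1.1 equiv), imidazole (2 equiv), DMF, rt
Reagents that add atoms: triisopropylsilyl chloride, CC(C)[Si](Cl)(C(C)C)C(C)C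
Why: Silyl ether formation from a primary benzylic alcohol with a silyl chloride and imidazole is routine, and the bulky TIPS ether should resist organolithium reagents later and is too hindered to direct ortho-metalation.

Step 2
Reactants: 2 [(2-bromo-4-fluorobenzyl)oxy]triisopropylsilane; 3 ethynyltrimethylsilane
Product: 4 ({4-fluoro-2-[(trimethylsilyl)ethynyl]benzyl}oxy)triisopropylsilane
Conditions: 3 (1.5 equiv), Pd(PPh3)2Cl2 (3 mol %), CuI (5 mol %), Et3N, 70 °C, sealed tube
Reagents that add atoms: none
Why: Sonogashira coupling, in which oxidative addition of zerovalent palladium into the aryl C–Br bond, transmetalation from the copper acetylide and reductive elimination should give the aryl alkyne, while the C–F bond and the silyl ether are inert and the trimethylsilyl cap prevents a second coupling.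

Step 3
Reactants: 4 ({4-fluoro-2-[(trimethylsilyl)ethynyl]benzyl}oxy)triisopropylsilane
Product: 5 [(2-ethynyl-4-fluorobenzyl)oxy]triisopropylsilane
Conditions: K2CO3 (0.2 equiv), MeOH/THF, rt
Reagents that add atoms: none
Why: Carbonate-catalysed methanolysis of the alkynyl C–Si bond (protodesilylation) is selective because an sp carbanion leaves silicon far more readily than an alkoxide leaves the hindered TIPS group.

Step 4
Reactants: 6 4-iodophenol
Product: 7 (4-iodophenoxy)triisopropylsilane
Conditions: TIPSCl (1.1 equiv), imidazole (2 equiv), DMF, rt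
Reagents that add atoms: triisopropylsilyl chloride, CC(C)[Si](Cl)(C(C)C)C(C)C
Why: Phenol silylation under the same silyl chloride and imidazole conditions should be fast, and the resulting aryl iodide serves twice, as the Sonogashira partner in step 5 and as the aryllithium source in step 7.

Step 5
Reactants: 5 [(2-ethynyl-4-fluorobenzyl)oxy]triisopropylsilane; 7 (4-iodophenoxy)triisopropylsilane
Product: 8 triisopropyl{[4-fluoro-2-({4-[(triisopropylsilyl)oxy]phenyl}ethynyl)benzyl]oxy}silane
Conditions: Pd(PPh3)2Cl2 (2 mol %), CuI (4 mol %), Et3N/THF, rt, degassed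
Reagents that add atoms: none
Why: Sonogashira coupling of an aryl iodide proceeds at room temperature even on an electron-rich ring, which spares the aryl silyl ether and the aryl fluoride, and rigorous degassing suppresses oxidative dimerisation of alkyne 5.

Step 6
Reactants: 9 4,4'-dihydroxybenzophenone
Product: 10 bis{4-[(triisopropylsilyl)oxy]phenyl}methanone
Conditions: TIPSCl (2.3 equiv), imidazole (5 equiv), DMF, rt
Reagents that add atoms: triisopropylsilyl chloride, CC(C)[Si](Cl)(C(C)C)C(C)C
Why: Twofold phenol silylation gives a non-enolisable, base-stable diaryl ketone whose bulky silyl ethers should survive the organolithium of step 7.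

Step 7
Reactants: 7 (4-iodophenoxy)triisopropylsilane; 8 triisopropyl{[4-fluoro-2-({4-[(triisopropylsilyl)oxy]phenyl}ethynyl)benzyl]oxy}silane; 10 bis{4-[(triisopropylsilyl)oxy]phenyl}methanone
Product: 15 [4'-(TIPS-oxy)-4-(TIPS-oxymethyl)-3-{[4-(TIPS-oxy)phenyl]ethynyl}biphenyl-2-yl]bis[4-(TIPS-oxy)phenyl]methanol (pentasilylated selaginellin carbinol), via aryllithium 11 (not isolated), via C1-lithiated fluoroarene 12 (not isolated), via ring A aryne 13 (not isolated), via 2-biaryllithium 14 (not isolated)
Conditions: 7 (2.5 equiv), t-BuLi (5.0 equiv), THF, −78 °C; 8 (1.0 equiv) added dropwise, −78 °C to rt; 10 (2.0 equiv), −78 °C to rt; aq NH4Cl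
Reagents that add atoms: none
Why: Iodine–lithium exchange on 7 gives aryllithium 11 free of alkyl halide; one equivalent of 11 removes C1–H of 8, the most acidic ring proton because it lies between fluorine and the sp carbon on C6, and the resulting 12 expels LiF on warming to give the C1–C2 aryne 13. A second equivalent of 11 adds to 13 at C2, the aryne carbon remote from the inductively withdrawing and space-demanding alkynyl group, so that the carbanion of 14 sits on C1 next to the sp carbon; 14 then adds to the non-enolisable ketone 10 to form the C1–C-alpha bond. The closest known reaction type is the coupling of an aryllithium with a fluoroarene through an aryne, followed by capture of the 2-biaryllithium by a benzophenone. No ring is closed and no stereocentre is formed. Two site selectivities are required, C1–H over C3–H in the metalation and C2 over C1 in the carbolithiation, and both rest on the C6 alkynyl group, while the TIPS ethers are too hindered and too weakly coordinating to steer lithiation onto the other rings. Inverse addition of 8 to excess 11 should keep 12, 13 and 14 from reacting with one another.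

Step 8
Reactants: 15 pentasilylated selaginellin carbinol
Product: 17 selaginellin, via pentahydroxy carbinol 16 (not isolated)
Conditions: TBAF (6 equiv), AcOH (8 equiv), THF, 0 °C to rt; aqueous work-up at pH 4–5
Reagents that add atoms: none
Why: Fluoride-mediated cleavage of all five Si–O bonds (silyl ether deprotection) should liberate carbinol 16, whose two 4-hydroxyphenyl groups on C-alpha make loss of water to the cross-conjugated quinone methide (fuchsone-type dehydration) facile in the acetic acid buffer, while that buffer keeps alkoxide basicity too low for oxygen to add to the C6 alkyne.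

Compound list
1 | (2-bromo-4-fluorophenyl)methanol | OCc1ccc(F)cc1Br | starting material
2 | [(2-bromo-4-fluorobenzyl)oxy]triisopropylsilane | CC(C)[Si](C(C)C)(C(C)C)OCc1ccc(F)cc1Br | intermediate
3 | ethynyltrimethylsilane | C#C[Si](C)(C)C | starting material
4 | ({4-fluoro-2-[(trimethylsilyl)ethynyl]benzyl}oxy)triisopropylsilane | CC(C)[Si](C(C)C)(C(C)C)OCc1ccc(F)cc1C#C[Si](C)(C)C | intermediate
5 | [(2-ethynyl-4-fluorobenzyl)oxy]triisopropylsilane | CC(C)[Si](C(C)C)(C(C)C)OCc1ccc(F)cc1C#C | intermediate
6 | 4-iodophenol | Oc1ccc(I)cc1 | starting material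
7 | (4-iodophenoxy)triisopropylsilane | CC(C)[Si](C(C)C)(C(C)C)Oc1ccc(I)cc1 | intermediate
8 | triisopropyl{[4-fluoro-2-({4-[(triisopropylsilyl)oxy]phenyl}ethynyl)benzyl]oxy}silane (key-step precursor) | CC(C)[Si](C(C)C)(C(C)C)OCc1ccc(F)cc1C#Cc1ccc(O[Si](C(C)C)(C(C)C)C(C)C)cc1 | intermediate
9 | 4,4'-dihydroxybenzophenone | O=C(c1ccc(O)cc1)c1ccc(O)cc1 | starting material
10 | bis{4-[(triisopropylsilyl)oxy]phenyl}methanone | O=C(c1ccc(O[Si](C(C)C)(C(C)C)C(C)C)cc1)c1ccc(O[Si](C(C)C)(C(C)C)C(C)C)cc1 | intermediate
11 | {4-[(triisopropylsilyl)oxy]phenyl}lithium | [Li]c1ccc(O[Si](C(C)C)(C(C)C)C(C)C)cc1 | intermediate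
12 | [6-fluoro-3-{[(triisopropylsilyl)oxy]methyl}-2-({4-[(triisopropylsilyl)oxy]phenyl}ethynyl)phenyl]lithium (8 lithiated at ring A C1) | CC(C)[Si](C(C)C)(C(C)C)OCc1ccc(F)c([Li])c1C#Cc1ccc(O[Si](C(C)C)(C(C)C)C(C)C)cc1 | intermediate
13 | ring A aryne with the triple bond between C1 and C2, C5 CH2O-TIPS and C6 arylethynyl retained | CC(C)[Si](C(C)C)(C(C)C)OCC1=C(C#Cc2ccc(O[Si](C(C)C)(C(C)C)C(C)C)cc2)C#CC=C1 | intermediate
14 | [4'-(TIPS-oxy)-4-(TIPS-oxymethyl)-3-{[4-(TIPS-oxy)phenyl]ethynyl}biphenyl-2-yl]lithium (lithium on ring A C1) | CC(C)[Si](C(C)C)(C(C)C)OCc1ccc(-c2ccc(O[Si](C(C)C)(C(C)C)C(C)C)cc2)c([Li])c1C#Cc1ccc(O[Si](C(C)C)(C(C)C)C(C)C)cc1 | intermediate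
15 | [4'-(TIPS-oxy)-4-(TIPS-oxymethyl)-3-{[4-(TIPS-oxy)phenyl]ethynyl}biphenyl-2-yl]bis[4-(TIPS-oxy)phenyl]methanol (key-step product) | OC(c1ccc(O[Si](C(C)C)(C(C)C)C(C)C)cc1)(c1ccc(O[Si](C(C)C)(C(C)C)C(C)C)cc1)c1c(-c2ccc(O[Si](C(C)C)(C(C)C)C(C)C)cc2)ccc(CO[Si](C(C)C)(C(C)C)C(C)C)c1C#Cc1ccc(O[Si](C(C)C)(C(C)C)C(C)C)cc1 | intermediate
16 | {4'-hydroxy-4-(hydroxymethyl)-3-[(4-hydroxyphenyl)ethynyl]biphenyl-2-yl}bis(4-hydroxyphenyl)methanol | OC(c1ccc(O)cc1)(c1ccc(O)cc1)c1c(-c2ccc(O)cc2)ccc(CO)c1C#Cc1ccc(O)cc1 | intermediate
17 | selaginellin | O=C1C=CC(=C(c2ccc(O)cc2)c2c(-c3ccc(O)cc3)ccc(CO)c2C#Cc2ccc(O)cc2)C=C1 | target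

Total step count: 8.
Longest linear sequence: 6 steps (steps 1, 2, 3, 5, 7 and 8). Steps 4 and 6 are side branches.

Steps most likely to fail

Step 7. Proton abstraction by the aryllithium may be slow or may occur at C3–H instead of C1–H, so that no aryne or the wrong aryne is formed. Fallback: from 8, LiN(i-Pr)2 in THF at −78 °C followed by iodine should give the C1 iodide triisopropyl{[4-fluoro-3-iodo-2-({4-[(triisopropylsilyl)oxy]phenyl}ethynyl)benzyl]oxy}silane F1. The low temperature lets the lithiated arene persist and settle on the most stabilised C1 position, and F1 is purified so that only C1-functionalised material goes forward. F1 and aryllithium 11 at −78 °C should then undergo iodine–lithium exchange, which places lithium on C1 regardless of C–H acidity. The route is rejoined at 12 and continues through 13 and 14 to 15 as in step 7. This fallback does not alter the direction of the carbolithiation.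

Step 8. Under fluoride, a benzylic or carbinol oxygen may add to the neighbouring alkyne, or cleavage of the primary silyl ether may stall in the buffered medium. Fallback: from 15, TBAF (4.2 equiv) with AcOH in THF at −20 to 0 °C should remove only the four aryl silyl ethers, and the buffer dehydrates the carbinol to the quinone methide with the C5 CH2O–TIPS group intact, selaginellin mono(triisopropylsilyl) ether F2. Aqueous HF in MeCN at rt then cleaves the remaining alkyl silyl ether under acidic conditions in which no alkoxide exists, and the route is rejoined at 17.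

Step 2. Oxidative addition into the ortho-substituted aryl bromide may be sluggish, with the volatile alkyne lost to copper-mediated dimerisation. Fallback: from 2, bromine–lithium exchange with n-BuLi in THF at −78 °C and quenching with DMF should give 5-fluoro-2-{[(triisopropylsilyl)oxy]methyl}benzaldehyde F3. Seyferth–Gilbert homologation with dimethyl (1-diazo-2-oxopropyl)phosphonate and K2CO3 in MeOH at rt should convert the aldehyde into the terminal alkyne, and the route is rejoined at 5 without passing through 4.

Further compounds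
F1 | step 7 | triisopropyl{[4-fluoro-3-iodo-2-({4-[(triisopropylsilyl)oxy]phenyl}ethynyl)benzyl]oxy}silane | CC(C)[Si](C(C)C)(C(C)C)OCc1ccc(F)c(I)c1C#Cc1ccc(O[Si](C(C)C)(C(C)C)C(C)C)cc1
F2 | step 8 | selaginellin mono(triisopropylsilyl) ether (silyl ether on the C5 hydroxymethyl group) | O=C1C=CC(=C(c2ccc(O)cc2)c2c(-c3ccc(O)cc3)ccc(CO[Si](C(C)C)(C(C)C)C(C)C)c2C#Cc2ccc(O)cc2)C=C1
F3 | step 2 | 5-fluoro-2-{[(triisopropylsilyl)oxy]methyl}benzaldehyde | CC(C)[Si](C(C)C)(C(C)C)OCc1ccc(F)cc1C=O
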